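Saturday's run, the neighbour of the flask I was asked about, showed a puzzle at its end.

| flask | starting material | coupling partner | time |
|---|---|---|---|
| Friday's | 0.400 M | 1.20 M |  |
| Monday's | 0.200 M | 1.00 M |  |
| Saturday's | 0.400 M | 2.40 M |  |
| Thursday's | 0.800 M | 2.40 M | 36 min |

| run | time / min | [target] / M |
|---|---|---|
| Friday's run | 1.6 | 0.0097 |
| Friday's run | 4.9 | 0.0352 |
| Friday's run | 9.3 | 0.0733 |
| Friday's run | 15 | 0.1412 |
| Friday's run | 21 | 0.2120 |
| Friday's run | 28 | 0.2690 |
| Friday's run | 36 | 0.3009 |
| Monday's run | 1.6 | 0.0044 |
| Monday's run | 4.9 | 0.0096 |
| Monday's run | 9.3 | 0.0222 |
| Monday's run | 15 | 0.0384 |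
| Monday's run | 21 | 0.0590 |
| Monday's run | 28 | 0.0788 |
| Monday's run | 36 | 0.0979 |
| Saturday's run | 1.6 | 0.0207 |
| Saturday's run | 4.9 | 0.0801 |
| Saturday's run | 9.3 | 0.1761 |
| Saturday's run | 15 | 0.2822 |
| Saturday's run | 21 | 0.3273 |
| Saturday's run | 28 | 0.3383 |
| Saturday's run | 36 | 0.3266 |

(scatter of a reading: 0.001 M)

- Overall: starting material + coupling partner -> target.
- Constant volume, constant temperature.
- The analysis sees a species whether free or bound.
- "The second partner" is coupling partner.
- An order is taken over about fifteen percent of the charge, up and down.

1. order of the initial rate in [starting material], near the charge of the Friday's run, the rate being that where two percent of its starting material are target (one fixed amount of target, the same in the runs compared)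
2. order of the initial rate in [coupling partner], near the charge of the Friday's run, the rate being that where two percent of its starting material are target
3. target in the Thursday's run at 36 min, as a share of the starting material charged

In Saturday's run the highest reading of target was 0.3383 M at 28 min and the last reading was 0.3266 M, yet 0.0617 M of the charge was not seen as target at that highest reading. Was that gap unreacted starting material? Between 9.3 min and 15 min I took the rate over the charge not yet seen as target, a pseudo-first-order pace c:

c = 0.109 min⁻¹

At that pace the gap would have yielded 0.006722 M min⁻¹ of new target, but the last two readings show target going down by 0.001462 M min⁻¹. So I read much of the gap as target already lost, and reckoned the run from two sides. The area under the whole target curve gives the time target spent in the flask, and the last reading gives what had gone.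

τ, area under Saturday's target curve per charge = 22.2 min

missing share at 36 min = 18.3%

λ = missing share / τ = 0.008275 min⁻¹

This λ, the loss constant, is the share of target lost per minute. It reads high if any starting material remained. A first-order loss takes shares, so Thursday's flask, with 2.40 M of coupling partner as on Saturday, keeps 1 − λτ of its charge. With Saturday's τ that is 81.6%, which I took as a ceiling, expecting Thursday's larger charge of starting material to bring the turnover forward.

The forecast gave 1.1, 1.1 and 81%, noting “Saturday's target falls late, so target is slowly lost”.

The simulation gave 1.0, 1.1 and 79.6%.

    2 coupling partner ⇌ reagent dimer, settled at all times (2.540 M⁻¹)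
    starting material + reagent dimer → target + coupling partner (0.03240 M⁻¹ min⁻¹)
    starting material + coupling partner + target → 2 target (0.8160 M⁻² min⁻¹)
    target → decomposed product (0.008040 min⁻¹)

At λ, Thursday's missing share corresponds to τ = 24.7 min, longer than Saturday's 22.2 min. In Thursday's flask the reagent dimer, held in balance with coupling partner, gave the first target, and that target then joined starting material and coupling partner in the second step. While target stood in the flask it passed to decomposed product at 0.00804 min⁻¹, leaving 79.6% of the charge at 36 min.

(The earlier runs and the new flask were computed with constants of no real substance.)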